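**Retrosynthetic overview**
- The target is opened at the epoxide: hydroxyl-directed C8–C9 epoxidation (C–O) and phenol desilylation of a dauc-8-ene 4-O-aroyl-6-ol.
- Key C–O disconnection: the hindered tertiary C4–O–acyl bond comes from a samarium-catalysed Tishchenko-type redox esterification of a 4-hydroxy-6-ketone with O-silyl vanillin, which also sets C6.
- The 4-hydroxy-6-ketone comes from oxidation of jaeschkeanadiol, itself from isopropyl addition to the C4 ketone of a trans-fused hydroazulenone.
- The seven-membered ring is formed second, by ring-closing metathesis; the five-membered ring is the starting cyclopentenone.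
- C1, C5 and C6 come from a copper-catalysed asymmetric conjugate methylation of 3-allylcyclopentenone with in-flask aldol to 3-methylbut-3-enal.

Assumption: daucane numbering is used for the bicycles (C1 angular-methyl carbon, C4 isopropyl-bearing carbon, C5 ring-fusion CH, C6 carbinol carbon, C8=C9 ring alkene); the phosphoramidite enantiomer in step 3 is the one that delivers methyl to the Si face of the enone β-carbon (checked on a quenched aliquot), and the minor C6 epimer of the aldol is carried along because C6 is reset in steps 6 and 8.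

**Step 1**
Reactants: 1 3-ethoxycyclopent-2-en-1-one
Product: 2 3-(prop-2-en-1-yl)cyclopent-2-en-1-one
Conditions: CH2=CHCH2MgBr (1.2 equiv), THF, 0 °C; then 1 M HCl, 0 °C, 15 min
Reagents that add atoms: allylmagnesium bromide, C=CC[Mg]Br
Why: Stork–Danheiser sequence, in which 1,2-addition to the vinylogous ester and brief cold acid hydrolysis with loss of ethanol transpose the carbonyl to give the 3-allyl enone without moving the skipped alkene into conjugation; no stereocentre.

**Step 2**
Reactants: 3 3-methylbut-3-en-1-ol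
Product: 4 3-methylbut-3-enal
Conditions: Dess–Martin periodinane (1.1 equiv), CH2Cl2, 0 °C to rt; filtered and used at once as a solution
Reagents that add atoms: none
Why: Dess–Martin oxidation of the primary homoallylic alcohol stops at the β,γ-unsaturated aldehyde under non-basic, non-aqueous conditions that do not isomerise it to the conjugated aldehyde; no stereocentre.

**Step 3**
Reactants: 2 3-(prop-2-en-1-yl)cyclopent-2-en-1-one; 4 3-methylbut-3-enal
Product: 6 (2S,3R)-2-[(1S)-1-hydroxy-3-methylbut-3-en-1-yl]-3-methyl-3-(prop-2-en-1-yl)cyclopentan-1-one, via dimethylaluminum enolate 5 (not isolated)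
Conditions: Me3Al (1.4 equiv), Cu(O2CC4H3S) (copper thiophene-2-carboxylate, 5 mol%), BINOL-derived N,N-bis(1-phenylethyl)phosphoramidite (10 mol%), Et2O, −30 °C; then 4 (2 equiv), THF, −78 to −40 °C; 1 M HCl quench
Reagents that add atoms: trimethylaluminum, C[Al](C)C
Why: Copper-catalysed asymmetric conjugate addition sets the quaternary C1 (R) under ligand control and gives a regiodefined aluminum enolate, which undergoes an aldol addition through a closed Zimmerman–Traxler transition state on the face anti to the larger allyl group (C5 S, side chain trans to allyl), giving mainly the anti 6S carbinol.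

**Step 4**
Reactants: 6 (2S,3R)-2-[(1S)-1-hydroxy-3-methylbut-3-en-1-yl]-3-methyl-3-(prop-2-en-1-yl)cyclopentan-1-one
Product: 7 (3aR,8S,8aS)-8-hydroxy-3a,6-dimethyl-3,3a,4,7,8,8a-hexahydroazulen-1(2H)-one (trans-fused; C4 ketone, 6α-OH, 1β-methyl, 5α-H)
Conditions: second-generation Grubbs catalyst RuCl2(=CHPh)(PCy3)(H2IMes) (5 mol%), CH2Cl2 (5 mM), 40 °C
Reagents that add atoms: none
Why: Ring-closing metathesis of the allyl and methallyl arms closes the seven-membered ring as the trisubstituted C8=C9 alkene with loss of ethene; no new stereocentre, the trans ring fusion follows from step 3, and any cis-fused isomer from the minor C5 epimer is removed here.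

**Step 5**
Reactants: 7 (3aR,8S,8aS)-8-hydroxy-3a,6-dimethyl-3,3a,4,7,8,8a-hexahydroazulen-1(2H)-one
Product: 8 jaeschkeanadiol, (1R,4R,5S,6S)-dauc-8-ene-4,6-diol [(3R,3aS,4S,8aR)-6,8a-dimethyl-3-(propan-2-yl)-1,2,3,3a,4,5,8,8a-octahydroazulene-3,4-diol]
Conditions: i-PrMgCl (3 equiv), CeCl3 (3 equiv), THF, −78 to 0 °C; aq. NH4Cl
Reagents that add atoms: isopropylmagnesium chloride, CC(C)[Mg]Cl
Why: Organocerium 1,2-addition (i-PrCeCl2 has low basicity, so enolisation, β-hydride reduction and retro-aldol are suppressed) occurs on the α face of the cyclopentanone, anti to the vicinal C5–C6 bond and the angular methyl, giving the 4β tertiary alcohol (4R).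

**Step 6**
Reactants: 8 jaeschkeanadiol
Product: 9 (1R,4R,5R)-4-hydroxydauc-8-en-6-one [(3R,3aR,8aR)-3-hydroxy-6,8a-dimethyl-3-(propan-2-yl)-2,3,3a,5,8,8a-hexahydroazulen-4(1H)-one]
Conditions: Dess–Martin periodinane (1.5 equiv), pyridine (5 equiv), CH2Cl2, 0 °C
Reagents that add atoms: none
Why: Buffered Dess–Martin oxidation converts only the secondary C6 carbinol (the tertiary C4–OH cannot be oxidised) into the β,γ-unsaturated ketone without conjugation, and erasing C6 makes both aldol epimers converge.

**Step 7**
Reactants: 10 vanillin (4-hydroxy-3-methoxybenzaldehyde)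
Product: 11 4-[(tert-butyldimethylsilyl)oxy]-3-methoxybenzaldehyde
Conditions: TBSCl (1.1 equiv), imidazole (2 equiv), CH2Cl2, rt
Reagents that add atoms: tert-butyldimethylsilyl chloride, CC(C)(C)[Si](C)(C)Cl
Why: Standard phenol silylation masks the acidic OH, which would otherwise protonate the samarium alkoxides needed in step 8; no stereocentre.

**Step 8**
Reactants: 9 (1R,4R,5R)-4-hydroxydauc-8-en-6-one; 11 4-[(tert-butyldimethylsilyl)oxy]-3-methoxybenzaldehyde
Product: 12 (1R,4R,5S,6S)-6-hydroxydauc-8-en-4-yl 4-[(tert-butyldimethylsilyl)oxy]-3-methoxybenzoate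
Conditions: SmI2 (30 mol%, premixed with 11), 11 (5 equiv), THF, −10 °C, dark; cold aq. NaHCO3 quench at full conversion
Reagents that add atoms: none
Why: Proposed new method: an Evans–Tishchenko-type redox esterification extended to a tertiary carbinol donor and an electron-rich aryl aldehyde, in which the trivalent samarium alkoxide of the C4–OH adds reversibly to 11 to give a samarium-bound hemiacetal chelated to the C6 ketone, and irreversible hydride transfer through a six-membered chair transition state turns the hemiacetal carbon into the ester carbonyl on O4 (no acylating agent is present, so O6 cannot compete) while delivering hydride to the β face of C6 to set the 6α-OH (6S, 1,3-anti); the closest known reaction is the SmI2-catalysed Evans–Tishchenko reduction of secondary β-hydroxy ketones.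

**Step 9**
Reactants: 12 (1R,4R,5S,6S)-6-hydroxydauc-8-en-4-yl 4-[(tert-butyldimethylsilyl)oxy]-3-methoxybenzoate
Product: 14 (1R,4R,5S,6S,8R,9S)-8,9-epoxy-6-hydroxydaucan-4-yl 4-hydroxy-3-methoxybenzoate, via silyl-protected epoxide 13 (not isolated)
Conditions: VO(acac)2 (5 mol%), t-BuOOH (1.5 equiv, decane), CH2Cl2, 0 °C to rt; then TBAF/AcOH (1:1, 1.2 equiv), THF, 0 °C
Reagents that add atoms: tert-butyl hydroperoxide, CC(C)(C)OO
Why: Vanadium-catalysed hydroxyl-directed epoxidation, in which the homoallylic 6α-OH binds the pentavalent vanadium tert-butylperoxide and delivers oxygen to the α face of C8=C9 (also the face remote from the angular methyl), sets 8R,9S, and acetic-acid-buffered fluoride then cleaves only the aryl silyl ether without ester migration or epoxide opening.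

**Compound list**
1 | 3-ethoxycyclopent-2-en-1-one | CCOC1=CC(=O)CC1 | starting material
2 | 3-(prop-2-en-1-yl)cyclopent-2-en-1-one | O=C1C=C(CC=C)CC1 | intermediate
3 | 3-methylbut-3-en-1-ol | CC(=C)CCO | starting material
4 | 3-methylbut-3-enal | CC(=C)CC=O | intermediate
5 | dimethylaluminum (3R)-3-methyl-3-(prop-2-en-1-yl)cyclopent-1-en-1-olate | C[Al](C)OC1=C[C@@](C)(CC=C)CC1 | intermediate
6 | (2S,3R)-2-[(1S)-1-hydroxy-3-methylbut-3-en-1-yl]-3-methyl-3-(prop-2-en-1-yl)cyclopentan-1-one | O=C1CC[C@](C)(CC=C)[C@H]1[C@@H](O)CC(C)=C | intermediate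
7 | (3aR,8S,8aS)-8-hydroxy-3a,6-dimethyl-3,3a,4,7,8,8a-hexahydroazulen-1(2H)-one | O=C1CC[C@]2(C)CC=C(C)C[C@H](O)[C@H]21 | intermediate
8 | jaeschkeanadiol, (1R,4R,5S,6S)-dauc-8-ene-4,6-diol | O[C@@]1(C(C)C)CC[C@]2(C)CC=C(C)C[C@H](O)[C@H]21 | intermediate
9 | (1R,4R,5R)-4-hydroxydauc-8-en-6-one | O[C@@]1(C(C)C)CC[C@]2(C)CC=C(C)CC(=O)[C@H]21 | intermediate
10 | vanillin | COc1cc(C=O)ccc1O | starting material
11 | 4-[(tert-butyldimethylsilyl)oxy]-3-methoxybenzaldehyde | COc1cc(C=O)ccc1O[Si](C)(C)C(C)(C)C | intermediate
12 | (1R,4R,5S,6S)-6-hydroxydauc-8-en-4-yl 4-[(tert-butyldimethylsilyl)oxy]-3-methoxybenzoate | COc1cc(C(=O)O[C@@]2(C(C)C)CC[C@]3(C)CC=C(C)C[C@H](O)[C@H]32)ccc1O[Si](C)(C)C(C)(C)C | intermediate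
13 | (1R,4R,5S,6S,8R,9S)-8,9-epoxy-6-hydroxydaucan-4-yl 4-[(tert-butyldimethylsilyl)oxy]-3-methoxybenzoate | COc1cc(C(=O)O[C@@]2(C(C)C)CC[C@]3(C)C[C@@H]4O[C@]4(C)C[C@H](O)[C@H]32)ccc1O[Si](C)(C)C(C)(C)C | intermediate
14 | (1R,4R,5S,6S,8R,9S)-8,9-epoxy-6-hydroxydaucan-4-yl 4-hydroxy-3-methoxybenzoate (8α,9α-epoxyjaeschkeanadiol 4-O-vanillate) | COc1cc(C(=O)O[C@@]2(C(C)C)CC[C@]3(C)C[C@@H]4O[C@]4(C)C[C@H](O)[C@H]32)ccc1O | target

**Step count**
Total steps: 9. Longest linear sequence: 7 (steps 1, 3, 4, 5, 6, 8, 9).

**Three steps most likely to fail**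

Step 8 (the proposed new reaction). The risks are slow hemiacetal formation at the tertiary oxygen, retro-aldol opening of the five-membered ring, migration of the aroyl group from O4 to O6 once the C6 samarium alkoxide has formed, and conjugation of the β,γ-unsaturated ketone. The fallback uses known chemistry, sets out from 8 and comes back at 12. Any 6-epimer of 8 is first converged by oxidation to 9 and hydroxyl-directed anti reduction with Me4NBH(OAc)3. Diol 8 is then silylated at the secondary hydroxyl only (TESCl, imidazole, DMF, 0 °C) to give the 6-O-triethylsilyl ether F3. Aldehyde 11 is oxidised (NaClO2, NaH2PO4, 2-methylbut-2-ene, t-BuOH/H2O) to 4-[(tert-butyldimethylsilyl)oxy]-3-methoxybenzoic acid F4, which 1-chloro-N,N,2-trimethylprop-1-en-1-amine converts under neutral conditions into the acid chloride F5. The lithium alkoxide of F3 (LiN(SiMe3)2, THF, −78 °C) is acylated with F5 to the doubly silylated ester F6, and PPTS in MeOH removes the alkyl triethylsilyl ether while leaving the aryl silyl ether, giving 12.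

Step 3. The risks are modest face selectivity at C5 (methyl versus allyl on the adjacent quaternary carbon), a sluggish aldol of the hindered aluminum enolate, and proton transfer to or isomerisation of aldehyde 4. The fallback sets out from 2 and comes back at 6. The conjugate addition is run as before, but enolate 5 is quenched with triethylsilyl triflate and the triethylsilyl enol ether F1 is isolated. F1 then undergoes a BF3·OEt2-mediated Mukaiyama aldol with 4 in CH2Cl2 at −78 °C; this open transition state has no basic enolate, and the Lewis-acid-bound aldehyde is bulkier and discriminates better between methyl and allyl, returning 6.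

Step 5. The risks are enolisation or retro-aldol of the β-alkoxy ketone and reduction of the ketone by β-hydride transfer from the isopropyl reagent. The fallback sets out from 7 and comes back at 8. Isopropenylmagnesium bromide with CeCl3 (a smaller sp2 nucleophile without β-hydrogens) is added from the same α face to give (1R,4S,5S,6S)-dauca-8,11-diene-4,6-diol F2. The 1,1-disubstituted alkene of F2 is then hydrogenated selectively with Wilkinson's catalyst RhCl(PPh3)3 under 1 atm H2 in benzene, leaving the trisubstituted ring alkene, to give 8.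

**Further compounds**
F1 | step 3 | triethyl{[(3R)-3-methyl-3-(prop-2-en-1-yl)cyclopent-1-en-1-yl]oxy}silane | CC[Si](CC)(CC)OC1=C[C@@](C)(CC=C)CC1
F2 | step 5 | (1R,4S,5S,6S)-dauca-8,11-diene-4,6-diol | O[C@@]1(C(C)=C)CC[C@]2(C)CC=C(C)C[C@H](O)[C@H]21
F3 | step 8 | (1R,4R,5S,6S)-6-[(triethylsilyl)oxy]dauc-8-en-4-ol | O[C@@]1(C(C)C)CC[C@]2(C)CC=C(C)C[C@H](O[Si](CC)(CC)CC)[C@H]21
F4 | step 8 | 4-[(tert-butyldimethylsilyl)oxy]-3-methoxybenzoic acid | COc1cc(C(=O)O)ccc1O[Si](C)(C)C(C)(C)C
F5 | step 8 | 4-[(tert-butyldimethylsilyl)oxy]-3-methoxybenzoyl chloride | COc1cc(C(=O)Cl)ccc1O[Si](C)(C)C(C)(C)C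
F6 | step 8 | (1R,4R,5S,6S)-6-[(triethylsilyl)oxy]dauc-8-en-4-yl 4-[(tert-butyldimethylsilyl)oxy]-3-methoxybenzoate | COc1cc(C(=O)O[C@@]2(C(C)C)CC[C@]3(C)CC=C(C)C[C@H](O[Si](CC)(CC)CC)[C@H]32)ccc1O[Si](C)(C)C(C)(C)C
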